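## Structural features

The target is a flavone: benzene ring A is fused through C4a–C8a to the 4-pyranone ring C, which carries phenyl ring B at C2 and only hydrogen at C3. Ring A is hexasubstituted, with oxygen on C5, C6, C7 and C8 (OMe, OH, OMe, OMe), so the one free hydroxyl at C6 lies between two methoxy groups. Ring B has a hydroxyl at C2' and a methoxy group at C6', so both positions ortho to the C2–C1' bond are occupied and that bond is hindered and twisted. There is no stereocentre and no configurationally stable axis, so no stereocentres stand next to each other and every problem is one of regiochemistry. The fragile points are C2 of ring C toward hydroxide (ring opening), the C5 methyl ether peri to the carbonyl toward Lewis acids, and the electron-rich hydroquinone and catechol intermediates toward oxidation in base. The real difficulty is to place four contiguous oxygens on ring A with exactly one left unmethylated, and to keep one ring B oxygen free next to a methyl ether. The key step uses the fact that C5–C8 map onto the four carbons of a squaric diester and that C4a=C8a is the unsubstituted enone double bond of a 2-aryl-4-pyranone already holding ring B. Ring A can therefore be grown onto the heterocycle by forming C4a–C5 (carbonyl addition) and then C8–C8a (electrocyclization).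

## Logic of the disconnections

Flavone numbering is used for all atoms, also in the pyranone stage (pyranone C5 = future C4a, pyranone C6 = future C8a).

**17 to 16.** The O–CH3 bond at C7 is cut. The ring expansion delivers the C6 and C7 oxygens as two like ester oxygens, so they can only be told apart afterwards. The C7 hydroxyl is para to C4a and conjugated with the C4 carbonyl, which makes it the most acidic of the three phenols of 16. The gain is that both oxygens can travel as the same protecting group. The demand is a methylation under acidity control (weak base, one equivalent of electrophile) that touches neither the C6 hydroxyl nor the ring B hydroxyl.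

**16 to 15.** Three O–benzyl bonds are cut (C6, C7, C2'). One hydrogenolysis removes all temporary groups, so no separate deprotection of ring B is needed. A silyl ether at the ring B oxygen was set aside: it could be lost under the carbonate and alkylating agent needed in the step before and would then be methylated for good. A benzyl ether is inert there and saves the fluoride step. The demand is that C2=C3 survives the hydrogenation.

**15 to 14.** The O–CH3 bonds at C5 and C8 are cut. The two hydroxyls created by the ring expansion are exactly two of the three that the target carries as methyl ethers. The demand is a forcing methylation for the hydrogen-bonded C5 hydroxyl, which is why 14 holds no base-labile group.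

**14 to 11.** The C8–C8a bond is cut, and with it ring A. The carbinol carbon of 11 becomes C5, the ketone carbon C8, and the two ester carbons C6 and C7. All four oxygens and ring A come from one four-carbon unit, and ring C with ring B is untouched. The demand is inward rotation of the pyranonyl group in the ring opening and closure at C8a.

**11 to 7 and 9.** The C4a–C5 bond is cut. The carbanion equivalent 10 at C4a adds to one of the two equivalent carbonyls of 9. The gain is two simple pieces, a halogenated pyranone and a symmetric diester. The demand is a metalated pyranone that survives long enough to add 1,2.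

**9 to 8.** The two ester O–CH2 bonds are cut, back to the parent diacid.

**7 to 2 and 5.** The C3–C4 bond (Claisen acylation) and the O1–C8a bond (ring closure with loss of methanol) are cut. The iodine arrives on 5 and is not introduced by halogenating the finished pyranone. A 2-aryl-4-pyranone has two nucleophilic α-carbons, C3 and C4a, and only a halogen carried in on the three-carbon piece is certain to sit at C4a. The demand is attack of the enolate of 2 at the ester carbonyl of 5 and a protected ring B oxygen, since a free one would close a chromone instead.

**5 to 3 and 2 to 1.** The C–I bond of 5 and the O–benzyl bond of 2 are cut, which leads to the two commercial materials.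

## Other disconnections considered

**Alternative 1:** The cut takes C2 out as carbon monoxide and breaks C1'–C2 and C2–C3. This leaves the ring B iodide 1-(benzyloxy)-2-iodo-3-methoxybenzene A1 and the ring A methyl ketone 1-[5-(benzyloxy)-3,4,6-trimethoxy-2-(methoxymethoxy)phenyl]ethan-1-one A2. In the forward step, zerovalent palladium from Pd(dba)2 and a bisphosphine inserts into the C–I bond of A1 and takes up CO. The aroylpalladium species acylates the enolate of A2 to give the 1,3-diketone 1-[5-(benzyloxy)-3,4,6-trimethoxy-2-(methoxymethoxy)phenyl]-3-[2-(benzyloxy)-6-methoxyphenyl]propane-1,3-dione A3. Acid would then remove the acetal and close ring C to 6,2'-bis(benzyloxy)-5,7,8,6'-tetramethoxyflavone A4, and hydrogenolysis would give 17.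

- In its favour: the route is convergent. Every ring A oxygen has its final substituent before the coupling, so no late selective methylation is needed; on this point it is the better plan. The end game is two steps against three, and no metalated pyranone is required.
- Against it: A2 is a hexasubstituted benzene with three kinds of oxygen substituent. Making it regiochemically pure is the main task of that route and is the problem the chosen plan solves in a single step. Both partners are di-ortho-substituted, so C-acylation of a hindered enolate by a hindered aroylpalladium should be slow, and direct α-arylation without CO can compete.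
- Comparison: the alternative depends on a catalytic cycle that is sensitive to steric load on both partners; the chosen plan depends on a unimolecular pericyclic cascade that needs only heat. After the key step the alternative is equal or better; over the whole route it is longer, because A2 needs its own ring A synthesis.

**Alternative 2:** The cut is C5–C6 inside ring A, so ring A is made before rings B and C. In the forward step, 4-hydroxy-2,3-dimethoxy-4-[(E)-2-methoxy-1-(2-methyl-1,3-dioxolan-2-yl)ethenyl]cyclobut-2-en-1-one A5 is heated. It would come from a squaric diester and an α-metalated β-methoxyvinyl ketal. Ring opening to a dienylketene and 6-electron electrocyclization onto the methoxy-bearing alkene carbon form C5–C6, and tautomerization gives 2-(2,5-dihydroxy-3,4,6-trimethoxyphenyl)-2-methyl-1,3-dioxolane A6.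

- In its favour: this is the same pericyclic chemistry as the chosen plan, but with a plain alkene terminus, the best established case; on precedent it is the better of the two. The oxygen pattern is exactly right. The C5, C7 and C8 methoxy groups are in place, and the two new hydroxyls are the C6 hydroxyl and the oxygen that becomes O1. No catechol has to be monomethylated, which is a clear advantage.
- Against it: the two hydroxyls of A6 must still be told apart. This is feasible after ketal cleavage, when one is hydrogen-bonded to the acetyl group. The alkenylmetal partner needs several steps. The step builds ring A only, so ring C and the hindered C2–C1' bond must still be made by a Baker–Venkataraman sequence with a 2,6-disubstituted ring B acid derivative, or through A2 and the coupling of alternative 1.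
- Comparison: it is equal or lower in mechanistic risk and better in regiochemical fidelity at C6 and C7. It is clearly worse in step economy and convergence, because its key step comes early and gives a small fragment.

**Alternative 3:** The cut is C2–C1', made intramolecular by an ester tether from the ring B oxygen to a carboxyl group on C3. The substrate is 2-bromo-3-methoxyphenyl 6-(benzyloxy)-5,7,8-trimethoxy-4-oxo-4H-chromene-3-carboxylate A7. Zerovalent palladium from Pd(OAc)2 and PCy3 inserts into the C1'–Br bond, and carbonate-assisted metalation at the chromone C2–H followed by reductive elimination forms C2–C1'. This closes the six-membered lactone of 9-(benzyloxy)-1,8,10,11-tetramethoxychromeno[4,3-b]chromene-6,7-dione A8. Lactone hydrolysis, decarboxylation at C3 and hydrogenolysis would lead to 17.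

- In its favour: the most hindered bond of the molecule is formed intramolecularly. The tether protects the ring B oxygen and is traceless. The ring A pattern is fixed beforehand, and no stoichiometric organometallic reagent is needed. In the way it makes the C2–C1' bond, it is equal to or better than the chosen plan.
- Against it: a chromone-3-carboxylic acid with the complete ring A is required, so the hexasubstituted ring has to be made first, as in alternative 1. The aryl ester is an activated ester and may not withstand K2CO3 at the temperature of the arylation. The later hydroxide step can open ring C at C2 as well as the lactone, and a decarboxylation is added.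
- Comparison: the alternative is equal on late regiochemistry and better for varying ring B. It is inferior in step economy and in that its key step builds no part of ring A.

Key step: step 6

Remark: the ring B oxygen is carried as a benzyl ether, a protecting-group choice that leaves the skeletons of the key-step precursor 11 and product 14 unchanged; benzyl bromide, benzyl alcohol and the other reagents are taken as commercial.

## Steps

Step 1
Reactants: 1 2'-hydroxy-6'-methoxyacetophenone
Product: 2 1-[2-(benzyloxy)-6-methoxyphenyl]ethan-1-one
Conditions: BnBr, K2CO3, DMF, 60 °C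
Reagents that add atoms: benzyl bromide, BrCc1ccccc1
Why: Williamson ether synthesis; K2CO3 in DMF deprotonates the hydrogen-bonded ortho-acyl phenol and the phenoxide is alkylated at oxygen. The benzyl ether is inert to enolate, acid, organomagnesium and thermal conditions and leaves together with the other benzyl groups in step 8.

Step 2
Reactants: 3 methyl (E)-3-methoxyacrylate
Product: 5 methyl (Z)-2-iodo-3-methoxyacrylate, via methyl 3-acetoxy-2-iodo-3-methoxypropanoate 4 (not isolated)
Conditions: NIS, AcOH, CH2Cl2, rt; then Et3N, rt
Reagents that add atoms: N-iodosuccinimide, O=C1CCC(=O)N1I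
Why: Iodo-acetoxylation of the enol ether (iodine at the nucleophilic C2, acetate at the oxocarbenium carbon) followed by base-induced elimination of acetic acid. The Z isomer with methoxy anti to the ester is the thermodynamically preferred geometry, and the geometry is erased in step 3 in any case.

Step 3
Reactants: 2 1-[2-(benzyloxy)-6-methoxyphenyl]ethan-1-one; 5 methyl (Z)-2-iodo-3-methoxyacrylate
Product: 7 2-[2-(benzyloxy)-6-methoxyphenyl]-5-iodo-4H-pyran-4-one, via (Z)-1-aryl-4-iodo-5-methoxypent-4-ene-1,3-dione 6 (not isolated)
Conditions: LiN(SiMe3)2 (2.2 equiv), THF, −78 °C; 5, −78 → 0 °C; aq. NH4Cl; crude, TFA, CH2Cl2, rt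
Reagents that add atoms: none
Why: Crossed Claisen condensation of the methyl ketone enolate with the acrylate ester gives the 1,3-diketone; under acid its aryl-ketone enol oxygen adds to the β-methoxy enone carbon and methanol is expelled (addition–elimination cyclization to a 4-pyranone). The iodine rides in on the carbon that becomes pyranone C5 (future C4a), so its position is fixed by construction, and the benzyl ether prevents closure to a chromone through the ring B oxygen.

Step 4
Reactants: 8 squaric acid
Product: 9 3,4-bis(benzyloxy)cyclobut-3-ene-1,2-dione (dibenzyl squarate)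
Conditions: BnOH, toluene, reflux, Dean–Stark
Reagents that add atoms: benzyl alcohol, OCc1ccccc1
Why: Squaric acid is a strong vinylogous carboxylic acid and catalyses its own esterification; azeotropic removal of water drives formation of the diester, the standard preparation of dialkyl squarates from primary alcohols.

Step 5
Reactants: 7 2-[2-(benzyloxy)-6-methoxyphenyl]-5-iodo-4H-pyran-4-one; 9 3,4-bis(benzyloxy)cyclobut-3-ene-1,2-dione
Product: 11 2,3-bis(benzyloxy)-4-{6-[2-(benzyloxy)-6-methoxyphenyl]-4-oxo-4H-pyran-3-yl}-4-hydroxycyclobut-2-en-1-one (racemic carbinol), via 4-oxo-4H-pyran-3-ylmagnesium chloride 10 (not isolated)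
Conditions: iPrMgCl·LiCl (1.1 equiv), THF, −40 °C; 9 (1.2 equiv), −40 → −10 °C; aq. NH4Cl
Reagents that add atoms: none
Why: Iodine–magnesium exchange at the α-iodo enone carbon is fast at low temperature and gives a magnesium reagent stabilised by the neighbouring carbonyl, as with 3-iodochromones; this hard nucleophile adds 1,2 to one of the two equivalent ketone carbonyls of the squaric diester, the usual entry to 4-substituted 4-hydroxycyclobutenones. The carbinol stereocentre forms racemic and is destroyed in step 6.

Step 6
Reactants: 11 2,3-bis(benzyloxy)-4-{6-[2-(benzyloxy)-6-methoxyphenyl]-4-oxo-4H-pyran-3-yl}-4-hydroxycyclobut-2-en-1-one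
Product: 14 6,7-bis(benzyloxy)-2-[2-(benzyloxy)-6-methoxyphenyl]-5,8-dihydroxy-4H-chromen-4-one, via (Z)-dienylketene 12 (not isolated), via 8aH-chromene-4,8-dione 13 (not isolated)
Conditions: toluene (degassed, 0.02 M), 110 °C, Ar
Reagents that add atoms: none
Why: Moore rearrangement, the thermal ring expansion known for 4-alkenyl- and 4-heteroaryl-4-hydroxycyclobutenones. Heating opens the cyclobutenone by conrotatory 4-electron cleavage of the bond between the carbinol carbon and the carbonyl carbon to give dienylketene 12; the hydroxyl, the strongest donor on the breaking bond, rotates outward, which turns the pyranonyl group inward and brings its free double bond next to the ketene carbon. A thermal disrotatory 6-electron electrocyclization of this 1,3,5-triene then joins the ketene carbon (future C8) to pyranone C6 (future C8a) and closes the six-membered carbocycle as dienone 13. Tautomerization moves the C8a hydrogen to oxygen, restores the pyranone and gives ring A as a hydroquinone with hydroxyls at C5 (former carbinol) and C8 (former ketene carbon) and the benzyloxy carbons at C6 and C7. No stereocentre remains, since the carbinol centre becomes sp2 and the transient C8a centre is lost on aromatization. The step needs the right sense of rotation and a single site of closure; the outward preference of the hydroxyl secures the first, and the substrate secures the second because the only other neighbour of C4a is the C4 carbonyl carbon. Dilution and exclusion of oxygen should keep the ketene from intermolecular trapping and the hydroquinone from oxidation to the quinone.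

Step 7
Reactants: 14 6,7-bis(benzyloxy)-2-[2-(benzyloxy)-6-methoxyphenyl]-5,8-dihydroxy-4H-chromen-4-one
Product: 15 6,7-bis(benzyloxy)-2-[2-(benzyloxy)-6-methoxyphenyl]-5,8-dimethoxy-4H-chromen-4-one
Conditions: Me2SO4, K2CO3, acetone, reflux, Ar
Reagents that add atoms: dimethyl sulfate, COS(=O)(=O)OC
Why: Phenol O-methylation; the free C8 hydroxyl reacts quickly and the hydrogen-bonded C5 hydroxyl under the prolonged reflux that is standard for 5-hydroxyflavones. No base-labile group is present, and the dimethyl ether can no longer be oxidised to a quinone.

Step 8
Reactants: 15 6,7-bis(benzyloxy)-2-[2-(benzyloxy)-6-methoxyphenyl]-5,8-dimethoxy-4H-chromen-4-one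
Product: 16 6,7-dihydroxy-2-(2-hydroxy-6-methoxyphenyl)-5,8-dimethoxy-4H-chromen-4-one
Conditions: H2 (1 atm), Pd/C (10 wt %), EtOAc–MeOH, rt
Reagents that add atoms: none
Why: Catalytic hydrogenolysis of three aryl benzyl ethers; the cross-conjugated C2=C3 bond of a flavone should survive these mild conditions if the reaction is stopped at complete debenzylation, and the methyl ethers are untouched.

Step 9
Reactants: 16 6,7-dihydroxy-2-(2-hydroxy-6-methoxyphenyl)-5,8-dimethoxy-4H-chromen-4-one
Product: 17 6,2'-dihydroxy-5,7,8,6'-tetramethoxyflavone
Conditions: MeI (1.05 equiv), Li2CO3 (1.1 equiv), DMF, 40 °C, Ar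
Reagents that add atoms: iodomethane, CI
Why: Williamson methylation under acidity control; the C7 hydroxyl is para to C4a and conjugated with the C4 carbonyl (a vinylogous acid), so the weak base ionises it alone, as in the selective 4-O-alkylation of 3,4-dihydroxybenzaldehyde and the 7-O-alkylation of 6,7-dihydroxyflavones. The C6 hydroxyl (para to the O1-bearing carbon) and the hydroxyl of the twisted ring B are less acidic and should remain unalkylated with one equivalent of iodomethane.

## Compound list

1 | 2'-hydroxy-6'-methoxyacetophenone | CC(=O)c1c(O)cccc1OC | starting material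
2 | 1-[2-(benzyloxy)-6-methoxyphenyl]ethan-1-one | CC(=O)c1c(OCc2ccccc2)cccc1OC | intermediate
3 | methyl (E)-3-methoxyacrylate | CO/C=C/C(=O)OC | starting material
4 | methyl 3-acetoxy-2-iodo-3-methoxypropanoate (mixture of racemic diastereomers) | COC(OC(C)=O)C(I)C(=O)OC | intermediate (not isolated)
5 | methyl (Z)-2-iodo-3-methoxyacrylate | CO/C=C(\I)C(=O)OC | intermediate
6 | (Z)-1-[2-(benzyloxy)-6-methoxyphenyl]-4-iodo-5-methoxypent-4-ene-1,3-dione | CO/C=C(\I)C(=O)CC(=O)c1c(OC)cccc1OCc1ccccc1 | intermediate (not isolated)
7 | 2-[2-(benzyloxy)-6-methoxyphenyl]-5-iodo-4H-pyran-4-one | COc1cccc(OCc2ccccc2)c1-c1cc(=O)c(I)co1 | intermediate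
8 | squaric acid (3,4-dihydroxycyclobut-3-ene-1,2-dione) | OC1=C(O)C(=O)C1=O | starting material
9 | 3,4-bis(benzyloxy)cyclobut-3-ene-1,2-dione (dibenzyl squarate) | O=C1C(=O)C(OCc2ccccc2)=C1OCc1ccccc1 | intermediate
10 | {6-[2-(benzyloxy)-6-methoxyphenyl]-4-oxo-4H-pyran-3-yl}magnesium chloride (LiCl complex) | COc1cccc(OCc2ccccc2)c1-c1cc(=O)c([Mg]Cl)co1 | intermediate (not isolated)
11 | 2,3-bis(benzyloxy)-4-{6-[2-(benzyloxy)-6-methoxyphenyl]-4-oxo-4H-pyran-3-yl}-4-hydroxycyclobut-2-en-1-one (racemic) | COc1cccc(OCc2ccccc2)c1-c1cc(=O)c(C2(O)C(OCc3ccccc3)=C(OCc3ccccc3)C2=O)co1 | intermediate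
12 | (3Z)-2,3-bis(benzyloxy)-4-{6-[2-(benzyloxy)-6-methoxyphenyl]-4-oxo-4H-pyran-3-yl}-4-hydroxybuta-1,3-dien-1-one | O=C=C(OCc1ccccc1)/C(OCc1ccccc1)=C(/O)c1coc(-c2c(OC)cccc2OCc2ccccc2)cc1=O | intermediate (not isolated)
13 | 6,7-bis(benzyloxy)-2-[2-(benzyloxy)-6-methoxyphenyl]-5-hydroxy-8aH-chromene-4,8-dione (racemic at C8a) | O=C1C(OCc2ccccc2)=C(OCc2ccccc2)C(O)=C2C(=O)C=C(c3c(OC)cccc3OCc3ccccc3)OC12 | intermediate (not isolated)
14 | 6,7-bis(benzyloxy)-2-[2-(benzyloxy)-6-methoxyphenyl]-5,8-dihydroxy-4H-chromen-4-one | COc1cccc(OCc2ccccc2)c1-c1cc(=O)c2c(O)c(OCc3ccccc3)c(OCc3ccccc3)c(O)c2o1 | intermediate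
15 | 6,7-bis(benzyloxy)-2-[2-(benzyloxy)-6-methoxyphenyl]-5,8-dimethoxy-4H-chromen-4-one | COc1cccc(OCc2ccccc2)c1-c1cc(=O)c2c(OC)c(OCc3ccccc3)c(OCc3ccccc3)c(OC)c2o1 | intermediate
16 | 6,7-dihydroxy-2-(2-hydroxy-6-methoxyphenyl)-5,8-dimethoxy-4H-chromen-4-one | COc1cccc(O)c1-c1cc(=O)c2c(OC)c(O)c(O)c(OC)c2o1 | intermediate
17 | 6,2'-dihydroxy-5,7,8,6'-tetramethoxyflavone | COc1cccc(O)c1-c1cc(=O)c2c(OC)c(O)c(OC)c(OC)c2o1 | target

## Step count and risk

Total step count: 9 (steps 1 to 9). Longest linear sequence: 7 steps (1, 3, 5, 6, 7, 8, 9, from compound 1; the branch from 3 through step 2 is equally long).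

Least certain steps:

**Step 6 (key step).** A 4-oxopyran-3-yl group has no direct precedent as the inward-rotating substituent; the closest cases are alkenyl and heteroaryl groups. The most likely failures are three: ring opening with the hydroxyl turned inward, after which the ketene is trapped by its own hydroxyl as a butenolide; slow electrocyclization onto the polarised pyranone double bond, which leaves the ketene open to intermolecular trapping; and oxidation of the hydroquinone during isolation.

The fallback changes the substrate. Starting from 11, the tertiary carbinol is methylated under neutral conditions (MeI, Ag2O, MeCN) to 2,3-bis(benzyloxy)-4-{6-[2-(benzyloxy)-6-methoxyphenyl]-4-oxo-4H-pyran-3-yl}-4-methoxycyclobut-2-en-1-one F1. A methoxy group cannot lactonise, and the ring opening is reversible, so only the productive rotamer is consumed. Thermolysis in toluene should then give the mono-protected hydroquinone 6,7-bis(benzyloxy)-2-[2-(benzyloxy)-6-methoxyphenyl]-8-hydroxy-5-methoxy-4H-chromen-4-one F2, which is not prone to quinone formation. Methylation of its C8 hydroxyl (MeI, K2CO3, acetone) returns to the route at 15.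

**Step 3.** The ester carbonyl of 5 is a deactivated vinylogous carbonate flanked by iodine. Acylation may therefore be slow and lose out to conjugate addition–elimination at the β-carbon or to dehydroiodination of 5 by the amide base.

The fallback introduces the iodine after ring formation. Starting from 2 and 3, the same Claisen condensation with the iodine-free ester gives (E)-1-[2-(benzyloxy)-6-methoxyphenyl]-5-methoxypent-4-ene-1,3-dione F3. Acid closes it to 2-[2-(benzyloxy)-6-methoxyphenyl]-4H-pyran-4-one F4. α-Iodination with I2 and pyridine in CH2Cl2 then runs by conjugate addition of pyridine at the unsubstituted C8a position, iodination of the enolate at C4a and elimination. This mechanism directs the halogen away from C3, whose neighbour C2 is blocked by the aryl group. The sequence returns to the route at 7; a regioisomeric iodide, if formed, would have to be removed here.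

**Step 5.** The metalated pyranone may fragment on warming by β-elimination of the ring oxygen (opening to an ynone enolate), may attack the C4 carbonyl of a second molecule, or may add too slowly to the squarate because the carbanion is stabilised.

The fallback avoids a basic carbanion. Starting from 7 and 9, a Nozaki–Hiyama–Kishi coupling (CrCl2 in excess, catalytic NiCl2, DMF, rt) generates a non-basic alkenylchromium species in the presence of the strained, activated ketone carbonyl of 9. After aqueous work-up it arrives directly at 11. This fallback makes no compound outside the compound list (entry F0).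

**Step 9.** Chemoselectivity may be lost: methylation could also occur at the ring B hydroxyl or at the C6 hydroxyl, a second methylation could follow, and the catechol could be oxidised under base.

The fallback replaces acidity-controlled alkylation by a protection sequence that relies on leaving-group ability. Starting from 16, peracetylation (Ac2O, pyridine) gives 6,7-diacetoxy-2-(2-acetoxy-6-methoxyphenyl)-5,8-dimethoxy-4H-chromen-4-one F5. The C7 acetate, the ester of the most acidic phenol, is cleaved selectively with thiophenol and imidazole in N-methylpyrrolidone at 0 °C to 6-acetoxy-2-(2-acetoxy-6-methoxyphenyl)-7-hydroxy-5,8-dimethoxy-4H-chromen-4-one F6. Mitsunobu etherification of the single free hydroxyl (MeOH, PPh3, DIAD, THF) gives 6-acetoxy-2-(2-acetoxy-6-methoxyphenyl)-5,7,8-trimethoxy-4H-chromen-4-one F7. Methanolysis of the two acetates (K2CO3, MeOH, rt) returns to the route at 17.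

## Further compounds

F1 | step 6 | 2,3-bis(benzyloxy)-4-{6-[2-(benzyloxy)-6-methoxyphenyl]-4-oxo-4H-pyran-3-yl}-4-methoxycyclobut-2-en-1-one (racemic) | COc1cccc(OCc2ccccc2)c1-c1cc(=O)c(C2(OC)C(OCc3ccccc3)=C(OCc3ccccc3)C2=O)co1
F2 | step 6 | 6,7-bis(benzyloxy)-2-[2-(benzyloxy)-6-methoxyphenyl]-8-hydroxy-5-methoxy-4H-chromen-4-one | COc1cccc(OCc2ccccc2)c1-c1cc(=O)c2c(OC)c(OCc3ccccc3)c(OCc3ccccc3)c(O)c2o1
F3 | step 3 | (E)-1-[2-(benzyloxy)-6-methoxyphenyl]-5-methoxypent-4-ene-1,3-dione | CO/C=C/C(=O)CC(=O)c1c(OC)cccc1OCc1ccccc1
F4 | step 3 | 2-[2-(benzyloxy)-6-methoxyphenyl]-4H-pyran-4-one | COc1cccc(OCc2ccccc2)c1-c1cc(=O)cco1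
F0 | step 5 | none | none
F5 | step 9 | 6,7-diacetoxy-2-(2-acetoxy-6-methoxyphenyl)-5,8-dimethoxy-4H-chromen-4-one | COc1cccc(OC(C)=O)c1-c1cc(=O)c2c(OC)c(OC(C)=O)c(OC(C)=O)c(OC)c2o1
F6 | step 9 | 6-acetoxy-2-(2-acetoxy-6-methoxyphenyl)-7-hydroxy-5,8-dimethoxy-4H-chromen-4-one | COc1cccc(OC(C)=O)c1-c1cc(=O)c2c(OC)c(OC(C)=O)c(O)c(OC)c2o1
F7 | step 9 | 6-acetoxy-2-(2-acetoxy-6-methoxyphenyl)-5,7,8-trimethoxy-4H-chromen-4-one | COc1cccc(OC(C)=O)c1-c1cc(=O)c2c(OC)c(OC(C)=O)c(OC)c(OC)c2o1
A1 | alternative 1 | 1-(benzyloxy)-2-iodo-3-methoxybenzene | COc1cccc(OCc2ccccc2)c1I
A2 | alternative 1 | 1-[5-(benzyloxy)-3,4,6-trimethoxy-2-(methoxymethoxy)phenyl]ethan-1-one | CC(=O)c1c(OCOC)c(OC)c(OC)c(OCc2ccccc2)c1OC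
A3 | alternative 1 | 1-[5-(benzyloxy)-3,4,6-trimethoxy-2-(methoxymethoxy)phenyl]-3-[2-(benzyloxy)-6-methoxyphenyl]propane-1,3-dione | COc1cccc(OCc2ccccc2)c1C(=O)CC(=O)c1c(OCOC)c(OC)c(OC)c(OCc2ccccc2)c1OC
A4 | alternative 1 | 6,2'-bis(benzyloxy)-5,7,8,6'-tetramethoxyflavone | COc1cccc(OCc2ccccc2)c1-c1cc(=O)c2c(OC)c(OCc3ccccc3)c(OC)c(OC)c2o1
A5 | alternative 2 | 4-hydroxy-2,3-dimethoxy-4-[(E)-2-methoxy-1-(2-methyl-1,3-dioxolan-2-yl)ethenyl]cyclobut-2-en-1-one (racemic) | CO/C=C(/C1(C)OCCO1)C1(O)C(OC)=C(OC)C1=O
A6 | alternative 2 | 2-(2,5-dihydroxy-3,4,6-trimethoxyphenyl)-2-methyl-1,3-dioxolane | COc1c(O)c(OC)c(OC)c(O)c1C1(C)OCCO1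
A7 | alternative 3 | 2-bromo-3-methoxyphenyl 6-(benzyloxy)-5,7,8-trimethoxy-4-oxo-4H-chromene-3-carboxylate | COc1cccc(OC(=O)c2coc3c(OC)c(OC)c(OCc4ccccc4)c(OC)c3c2=O)c1Br
A8 | alternative 3 | 9-(benzyloxy)-1,8,10,11-tetramethoxychromeno[4,3-b]chromene-6,7-dione | COc1cccc2OC(=O)c3c(-c12)oc1c(OC)c(OC)c(OCc4ccccc4)c(OC)c1c3=O
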